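**Assumption:** (R)-lavandulol and (R)-2-methylbutanoic acid are bought as single enantiomers; everything else is a bulk chemical.

**Locants used for the target (6-oxabicyclo[3.2.1]octane):** C1 prenyl-bearing bridgehead, C2 CH2, C3 CH(prenyl), C4 CMe2, C5 acyl-bearing bridgehead, O6, C7 lactone C=O, C8 ketone.

## Retrosynthetic overview

1. Both target rings come from one operation: a rhodium carbenoid is formally inserted into the tertiary-alkyl C–O bond of a δ-lactone carrying a 2-diazo-1,3-diketone arm, forming C4–C5 (cyclohexanone) and C5–O6 (γ-lactone) together.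
2. The diazo-diketone arm (C8–C5 bond) comes from C-acylation of an (R)-diazoketone, made from (R)-2-methylbutanoic acid, by the acid chloride of a δ-lactone malonic half-acid.
3. The quaternary C1 centre is set by prenylating the dianion of that lactone acid, trans to the C3 prenyl group (1,3-induction inside the ring).
4. The lactone acid comes from di-tert-butyl malonate and (R)-lavandulyl iodide (C1–C2 bond), selective hydration of the isopropenyl group and acid lactonisation; C3 is bought with (R)-lavandulol.
5. Ring order: a temporary δ-lactone first (step 3), then cyclohexanone and γ-lactone together in the last step, where the δ-lactone is consumed.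

## Route

Step 1
Reactants: 1 (R)-lavandulol
Product: 2 (R)-lavandulyl iodide
Conditions: PPh3, I2, imidazole, CH2Cl2, 0 °C → rt
Reagents that add atoms: iodine, II
Why: Appel-type iodination replaces the primary OH by SN2 at CH2 and leaves the adjacent stereocentre (target C3) untouched; no later step makes or breaks a bond at this centre.

Step 2
Reactants: 2 (R)-lavandulyl iodide; 3 di-tert-butyl malonate
Product: 4 di-tert-butyl 2-[(2S)-5-methyl-2-(prop-1-en-2-yl)hex-4-en-1-yl]propanedioate
Conditions: NaH, 3 (1.5 equiv), THF–DMF, 0 → 60 °C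
Reagents that add atoms: none
Why: Malonic ester alkylation (SN2 of the soft sodium malonate on the primary iodide) builds the C1–C2 bond; excess malonate suppresses dialkylation, and the descriptor changes only through CIP priorities.

Step 3
Reactants: 4 di-tert-butyl 2-[(2S)-5-methyl-2-(prop-1-en-2-yl)hex-4-en-1-yl]propanedioate
Product: 6 (5S)-6,6-dimethyl-5-(3-methylbut-2-en-1-yl)-2-oxooxane-3-carboxylic acid (C3 epimers), via tertiary alcohol 5 (not isolated)
Conditions: Co(acac)2 (20 mol %), PhSiH3, O2 (1 atm), i-PrOH, rt; evaporate; then CF3CO2H–CH2Cl2 (1:4), 0 °C → rt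
Reagents that add atoms: dioxygen, O=O
Why: Mukaiyama hydration (cobalt-hydride hydrogen-atom transfer, Markovnikov) selects the 1,1-disubstituted alkene over the trisubstituted prenyl alkene, then acid removes both tert-butyl groups and closes the tertiary alcohol onto one carboxyl as the δ-lactone; the malonate carbon stays epimerisable and is left unassigned.

Step 4
Reactants: 6 (5S)-6,6-dimethyl-5-(3-methylbut-2-en-1-yl)-2-oxooxane-3-carboxylic acid; 7 prenyl bromide
Product: 8 (3S,5S)-6,6-dimethyl-3,5-bis(3-methylbut-2-en-1-yl)-2-oxooxane-3-carboxylic acid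
Conditions: LiN(i-Pr)2 (2.2 equiv), THF, −78 °C; 7, −78 → −30 °C; cold 0.5 M HCl work-up
Reagents that add atoms: none
Why: Alkylation of the lithium dianion of the malonic half-ester, where the electrophile enters axially on the half-chair enolate, syn to the axial H and trans to the equatorial prenyl group of ring carbon 5, which sets the quaternary centre (target C1) relative to C3 by 1,3-induction in the ring.

Step 5
Reactants: 9 (R)-2-methylbutanoic acid
Product: 11 (3R)-1-diazo-3-methylpentan-2-one, via acid chloride 10 (not isolated)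
Conditions: (COCl)2, DMF (cat.), CH2Cl2, 0 °C → rt; evaporate; then Me3SiCHN2, THF–MeCN, 0 °C → rt
Reagents that add atoms: (trimethylsilyl)diazomethane, C[Si](C)(C)C=[N+]=[N-]
Why: Arndt–Eistert-type acylation of the silyl diazomethane by the acid chloride, run without amine base so that no ketene forms and the α-stereocentre is kept.

Step 6
Reactants: 8 (3S,5S)-6,6-dimethyl-3,5-bis(3-methylbut-2-en-1-yl)-2-oxooxane-3-carboxylic acid; 11 (3R)-1-diazo-3-methylpentan-2-one
Product: 14 (3S,5S)-3-[(4R)-2-diazo-4-methyl-3-oxohexanoyl]-6,6-dimethyl-3,5-bis(3-methylbut-2-en-1-yl)oxan-2-one, via acid chloride 12 (not isolated), via lithiated diazoketone 13 (not isolated)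
Conditions: 8, 1-chloro-N,N,2-trimethylprop-1-en-1-amine, CH2Cl2, 0 °C → rt, evaporate; 11, LiN(SiMe3)2, THF, −78 °C; combine at −78 °C
Reagents that add atoms: none
Why: C-acylation of a metalated diazocarbonyl compound, in which the diazoketone is deprotonated at the diazo carbon and attacks the non-enolisable acid chloride to form the C8–C5 bond; the acid chloride is made under neutral conditions, so neither the prenyl groups, the tertiary lactone nor the sec-butyl centre is disturbed.

Step 7
Reactants: 14 (3S,5S)-3-[(4R)-2-diazo-4-methyl-3-oxohexanoyl]-6,6-dimethyl-3,5-bis(3-methylbut-2-en-1-yl)oxan-2-one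
Product: 16 (1S,3S,5S)-4,4-dimethyl-5-[(2R)-2-methylbutanoyl]-1,3-bis(3-methylbut-2-en-1-yl)-6-oxabicyclo[3.2.1]octane-7,8-dione, via carbonyl ylide 15 (not isolated)
Conditions: Rh2(OAc)4 (2 mol %), PhH (0.005 M), 80 °C, slow addition of 14
Reagents that add atoms: none
Why: Proposed new method: the electrophilic rhodium carbenoid at the diazo carbon is captured by the neighbouring lactone carbonyl oxygen to give the five-membered carbonyl ylide 15, whose tert-alkyl oxocarbenium unit releases the tertiary carbon C4, and the tethered cation is caught by the diketone-stabilised ylide carbon (the same product arises if the carbenoid attacks the ring oxygen and the oxonium ylide undergoes a Stevens [1,2]-shift), so the carbene carbon is formally inserted into the C(tert)–O bond and the cyclohexanone (C4–C5) and γ-lactone (C5–O6) form together, with C5 fixed by the bridge to the preset C1 and C3 centres and the C3 prenyl equatorial; closest known reaction types are carbonyl-ylide formation from ester carbonyls with divalent rhodium carbenoids, loss of tert-alkyl groups from O-alkylated ester oxocarbenium ions (tert-butyl ester to lactone closures) and Stevens shifts of oxonium ylides.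

## Compound list

1 | (R)-lavandulol, (2R)-5-methyl-2-(prop-1-en-2-yl)hex-4-en-1-ol | OC[C@H](CC=C(C)C)C(C)=C | starting material
2 | (R)-lavandulyl iodide, (2R)-1-iodo-5-methyl-2-(prop-1-en-2-yl)hex-4-ene | IC[C@H](CC=C(C)C)C(C)=C | intermediate
3 | di-tert-butyl malonate | CC(C)(C)OC(=O)CC(=O)OC(C)(C)C | starting material
4 | di-tert-butyl 2-[(2S)-5-methyl-2-(prop-1-en-2-yl)hex-4-en-1-yl]propanedioate (same spatial arrangement as in 1) | CC(C)(C)OC(=O)C(C[C@H](CC=C(C)C)C(C)=C)C(=O)OC(C)(C)C | intermediate
5 | di-tert-butyl 2-[(2S)-2-(2-hydroxypropan-2-yl)-5-methylhex-4-en-1-yl]propanedioate | CC(C)(C)OC(=O)C(C[C@H](CC=C(C)C)C(C)(C)O)C(=O)OC(C)(C)C | intermediate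
6 | (5S)-6,6-dimethyl-5-(3-methylbut-2-en-1-yl)-2-oxooxane-3-carboxylic acid, mixture of C3 epimers | OC(=O)C1C[C@H](CC=C(C)C)C(C)(C)OC1=O | intermediate
7 | prenyl bromide, 1-bromo-3-methylbut-2-ene | CC(C)=CCBr | starting material
8 | (3S,5S)-6,6-dimethyl-3,5-bis(3-methylbut-2-en-1-yl)-2-oxooxane-3-carboxylic acid, 3-prenyl trans to 5-prenyl | OC(=O)[C@]1(CC=C(C)C)C[C@H](CC=C(C)C)C(C)(C)OC1=O | intermediate
9 | (R)-2-methylbutanoic acid | CC[C@@H](C)C(=O)O | starting material
10 | (R)-2-methylbutanoyl chloride | CC[C@@H](C)C(=O)Cl | intermediate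
11 | (3R)-1-diazo-3-methylpentan-2-one | CC[C@@H](C)C(=O)C=[N+]=[N-] | intermediate
12 | (3R,5S)-6,6-dimethyl-3,5-bis(3-methylbut-2-en-1-yl)-2-oxooxane-3-carbonyl chloride (same spatial arrangement as 8) | ClC(=O)[C@]1(CC=C(C)C)C[C@H](CC=C(C)C)C(C)(C)OC1=O | intermediate
13 | (3R)-1-diazo-1-lithio-3-methylpentan-2-one | CC[C@@H](C)C(=O)C([Li])=[N+]=[N-] | intermediate
14 | (3S,5S)-3-[(4R)-2-diazo-4-methyl-3-oxohexanoyl]-6,6-dimethyl-3,5-bis(3-methylbut-2-en-1-yl)oxan-2-one | CC[C@@H](C)C(=O)C(=[N+]=[N-])C(=O)[C@]1(CC=C(C)C)C[C@H](CC=C(C)C)C(C)(C)OC1=O | intermediate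
15 | carbonyl ylide: lactone carbonyl oxygen of 14 bonded to the former diazo carbon (oxocarbenium at the lactone carbon, carbanion between the two ketones), other centres as in 14 | CC[C@@H](C)C(=O)[C-]1[O+]=C2OC(C)(C)[C@@H](CC=C(C)C)C[C@@]2(CC=C(C)C)C1=O | intermediate
16 | (1S,3S,5S)-4,4-dimethyl-5-[(2R)-2-methylbutanoyl]-1,3-bis(3-methylbut-2-en-1-yl)-6-oxabicyclo[3.2.1]octane-7,8-dione | CC[C@@H](C)C(=O)[C@@]12OC(=O)[C@@](CC=C(C)C)(C[C@H](CC=C(C)C)C1(C)C)C2=O | target

## Step count and risks

Total steps: 7. Longest linear sequence: 6 (steps 1, 2, 3, 4, 6, 7); step 5 is the side branch.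

**Step 7 (key ring switch).** This step is unprecedented as a whole. The carbenoid may instead cyclopropanate the prenyl group on the quaternary carbon or insert into the C5–H bond of the oxanone. The zwitterion may also collapse by O-alkylation (a pyran enol ether) or by proton loss (a monocyclic 5-acylfuran-2,4-dione).
Fallback, from 14 back to 16 by a stepwise polar sequence: 14 is decomposed with Rh2(OAc)4 in wet THF at rt, where O–H insertion into the large excess of water gives the 2-hydroxy-1,3-diketone F1. BF3·OEt2 in CH2Cl2 at −40 °C then ionises only the tertiary lactone C–O bond (no alkene protonation). The hydrogen-bonded enol of F1 is alkylated at carbon by the tethered cation, placing OH axial and the acyl group equatorial, to give the hydroxy keto acid F2. F2 lactonises in the same pot, or with 2,4,6-trichlorobenzoyl chloride, Et3N and DMAP, to 16.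

**Step 4 (quaternary centre).** The facial selectivity of the dianion rests on a half-chair argument and could be modest; O-alkylation of the carboxylate is a minor risk. 8 must be kept away from strong acid, because lactone ionisation would let the two carboxyl carbons change roles and scramble this centre.
Fallback, from 6 back to 8 through a soft mono-enolate and π-prenyl palladium chemistry instead of the hard dianion: 6 is esterified (EDC, DMAP, Me3SiCH2CH2OH) to the 2-(trimethylsilyl)ethyl ester F3. F3 is prenylated with methyl prenyl carbonate and Pd(PPh3)4 (zerovalent palladium; a chiral bisphosphine can be added to reinforce the ring bias) to the quaternary ester F4. Bu4NF in THF at 0 °C then releases 8 without acid.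

**Step 6 (hindered acylation).** The acid chloride sits on a fully substituted carbon, so attack by the lithiated diazoketone may be slow relative to its decomposition.
Fallback, from 12 back to 14 with the roles of the two acyl partners exchanged: 12 is treated with Me3SiCHN2 (as in step 5) to give the lactone diazomethyl ketone F5. Its lithio derivative (LiN(SiMe3)2, THF, −78 °C) is acylated by the small acid chloride 10 to give 14.

## Further compounds

F1 | step 7 | (3S,5S)-3-[(4R)-2-hydroxy-4-methyl-3-oxohexanoyl]-6,6-dimethyl-3,5-bis(3-methylbut-2-en-1-yl)oxan-2-one, carbinol centre unassigned | CC[C@@H](C)C(=O)C(O)C(=O)[C@]1(CC=C(C)C)C[C@H](CC=C(C)C)C(C)(C)OC1=O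
F2 | step 7 | 3-hydroxy-4,4-dimethyl-3-[(2R)-2-methylbutanoyl]-1,5-bis(3-methylbut-2-en-1-yl)-2-oxocyclohexane-1-carboxylic acid, OH cis to CO2H, ring centres as in 16 | CC[C@@H](C)C(=O)[C@@]1(O)C(C)(C)[C@@H](CC=C(C)C)C[C@](CC=C(C)C)(C(=O)O)C1=O
F3 | step 4 | 2-(trimethylsilyl)ethyl (5S)-6,6-dimethyl-5-(3-methylbut-2-en-1-yl)-2-oxooxane-3-carboxylate, C3 epimers | C[Si](C)(C)CCOC(=O)C1C[C@H](CC=C(C)C)C(C)(C)OC1=O
F4 | step 4 | 2-(trimethylsilyl)ethyl 6,6-dimethyl-3,5-bis(3-methylbut-2-en-1-yl)-2-oxooxane-3-carboxylate, ring centres as in 8 | C[Si](C)(C)CCOC(=O)[C@]1(CC=C(C)C)C[C@H](CC=C(C)C)C(C)(C)OC1=O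
F5 | step 6 | 3-(2-diazoacetyl)-6,6-dimethyl-3,5-bis(3-methylbut-2-en-1-yl)oxan-2-one, ring centres as in 14 | [N-]=[N+]=CC(=O)[C@]1(CC=C(C)C)C[C@H](CC=C(C)C)C(C)(C)OC1=O
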